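The octalin core is disconnected across C5–C10 and C8–C9: an intramolecular Diels–Alder reaction of an acyclic trienoate closes rings A and B together and sets C5, C9 and C10 (plus a transient C8 centre). It exploits the C1–C4 segment of ring A (C2 carbonyl as dioxolane, C3 carbinol, C4 gem-dimethyl) as a four-atom tether that joins the C5=C6–C7=C8 diene to the C9=C10 3-methyl-enoate; ring B's olefin is later shifted from C6=C7 to C7=C8. The precursor is a (2E,8E,10E)-dodecatrienoate built from (S)-pantolactone, which supplies C2–C5 and the C3 stereocentre that steers the cycloaddition. The C11–C15 chain is added by sulfone alkylation.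

Key step: step 11

Remark: ring atoms are numbered as in labdanes and drimanes (ring A = C1–C5 and C10, ring B = C5–C10, C11 on C9); the target is the ent-labdane (3S,5S,9R,10S,13E), whose C3 configuration corresponds to (S)-pantolactone. TBSO = tert-butyldimethylsilyloxy.

Step 1
Reactants: 1 (S)-pantolactone
Product: 2 (2S)-2,4-dihydroxy-N-methoxy-N,3,3-trimethylbutanamide
Conditions: MeNH(OMe)·HCl (3 equiv), AlMe3 (3 equiv), CH2Cl2, 0 °C → rt; aq. KNaC4H4O6 work-up; used crude
Reagents that add atoms: N,O-dimethylhydroxylamine hydrochloride (CNOC.Cl)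
Why: Weinreb aminolysis of the lactone by the aluminium amide opens the ring without touching the C3 stereocentre and gives an acyl donor that later stops at the ketone stage.

Step 2
Reactants: 2 Weinreb amide diol
Product: 3 (2S)-2,4-bis(TBSO)-N-methoxy-N,3,3-trimethylbutanamide
Conditions: TBSOTf (2.5 equiv), 2,6-lutidine (4 equiv), CH2Cl2, 0 °C → rt
Reagents that add atoms: tert-butyldimethylsilyl trifluoromethanesulfonate (CC(C)(C)[Si](C)(C)OS(=O)(=O)C(F)(F)F)
Why: Silyl triflate silylation caps the primary and the hindered secondary hydroxyl in one operation and blocks relactonization, so no lactol can form once C2 becomes a ketone.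

Step 3
Reactants: 3 bis-silyl Weinreb amide; 4 2-methylallylmagnesium chloride
Product: 6 (5S)-5,7-bis(TBSO)-2,6,6-trimethylhept-1-en-4-one, via magnesium chelate 5 (not isolated)
Conditions: 4 (2 equiv, 0.5 M in THF), THF, −78 → −20 °C; cold sat. NH4Cl
Reagents that add atoms: none
Why: Grignard addition to a Weinreb amide stops at the chelated tetrahedral adduct, which collapses to the β,γ-unsaturated ketone only on cold buffered quench, so over-addition, olefin conjugation and epimerization at C3 should be avoided.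

Step 4
Reactants: 6 methallyl ketone
Product: 7 2-[(1S)-1,3-bis(TBSO)-2,2-dimethylpropyl]-2-(2-methylprop-2-en-1-yl)-1,3-dioxolane
Conditions: TMSOCH2CH2OTMS (4 equiv), TMSOTf (0.1 equiv), CH2Cl2, −78 → −20 °C; pyridine quench
Reagents that add atoms: 1,2-bis(trimethylsilyloxy)ethane (C[Si](C)(C)OCCO[Si](C)(C)C)
Why: Noyori ketalization under aprotic, low-temperature conditions is driven by Si–O–Si formation, suits hindered ketones, and should leave the β,γ-olefin in place and both silyl ethers intact.

Step 5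
Reactants: 7 methallyl dioxolane
Product: 9 1-{2-[(1S)-1,3-bis(TBSO)-2,2-dimethylpropyl]-1,3-dioxolan-2-yl}propan-2-one, via ozonide 8 (not isolated)
Conditions: O3, CH2Cl2, −78 °C; then PPh3 (1.5 equiv), −78 °C → rt
Reagents that add atoms: ozone ([O-][O+]=O)
Why: Ozonolysis of the only olefin with reductive cleavage of the ozonide unveils the methyl ketone (C10 with its methyl), and nothing else in 7 is oxidizable under these conditions.

Step 6
Reactants: 9 methyl ketone; 10 trimethyl phosphonoacetate
Product: 12 methyl (2E)-4-{2-[(1S)-1,3-bis(TBSO)-2,2-dimethylpropyl]-1,3-dioxolan-2-yl}-3-methylbut-2-enoate, via sodium phosphonate 11 (not isolated)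
Conditions: 10 (1.6 equiv), NaH (1.5 equiv), THF, 0 °C; then 9, rt → 50 °C; chromatographic removal of the minor Z isomer
Reagents that add atoms: none
Why: Horner–Wadsworth–Emmons olefination of the methyl ketone should place the bulky CH2–ketal residue trans to CO2Me (E), and the geometry is purified here because it later fixes C9 relative to C10.

Step 7
Reactants: 12 bis-silyl enoate
Product: 13 methyl (2E)-4-{2-[(1S)-1-(TBSO)-3-hydroxy-2,2-dimethylpropyl]-1,3-dioxolan-2-yl}-3-methylbut-2-enoate
Conditions: HF·pyridine, pyridine, THF, 0 °C → rt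
Reagents that add atoms: none
Why: Selective desilylation with buffered HF·pyridine should cleave the primary silyl ether much faster than the secondary one, which is shielded by the gem-dimethyl and ketal carbons.

Step 8
Reactants: 13 primary alcohol
Product: 14 methyl (2E)-4-{2-[(1S)-1-(TBSO)-2,2-dimethyl-3-oxopropyl]-1,3-dioxolan-2-yl}-3-methylbut-2-enoate
Conditions: Dess–Martin periodinane (1.5 equiv), CH2Cl2, 0 °C → rt
Reagents that add atoms: none
Why: Dess–Martin oxidation gives the non-enolizable neopentyl aldehyde (C5) under near-neutral conditions that ketal, silyl ether and enoate tolerate.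

Step 9
Reactants: 14 aldehyde
Product: 15 methyl (2E)-4-{2-[(1S,3E)-1-(TBSO)-4-iodo-2,2-dimethylbut-3-en-1-yl]-1,3-dioxolan-2-yl}-3-methylbut-2-enoate
Conditions: CrCl2 (6 equiv), CHI3 (2 equiv), THF/dioxane, 0 °C → rt
Reagents that add atoms: iodoform (IC(I)I)
Why: Takai iodo-olefination homologates the hindered aldehyde to the (E)-vinyl iodide (C5=C6) with the high E preference typical of α-branched aldehydes and leaves the enoate untouched.

Step 10
Reactants: 15 vinyl iodide; 16 (E)-prop-1-enylboronic acid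
Product: 17 methyl (2E,6S,8E,10E)-6-(TBSO)-5,5-(ethylenedioxy)-3,7,7-trimethyldodeca-2,8,10-trienoate
Conditions: 16 (1.5 equiv), Pd(PPh3)4 (5 mol%), K3PO4 (3 equiv, aq.), THF, 50 °C, degassed
Reagents that add atoms: none
Why: Suzuki–Miyaura coupling proceeds with retention at both sp2 carbons, so the (E,E)-diene C5=C6–C7=C8 is obtained geometrically defined, which an allylic ylide would not guarantee.

Step 11
Reactants: 17 trienoate
Product: 18 methyl (3S,5S,8R,9R,10R)-3-(TBSO)-2,2-(ethylenedioxy)drim-6-en-11-oate (trans-fused; 8-Me, 9-CO2Me, 10-Me and 3-OTBS on one face, H-5 on the other)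
Conditions: PhMe (0.01 M), BHT (0.1 equiv), base-washed sealed tube, 190 °C, 36 h; diastereomers separated by chromatography
Reagents that add atoms: none
Why: This is a concerted, suprafacial [4π+2π] cycloaddition of the C5=C6–C7=C8 diene onto the C9=C10 enoate, a type 1 intramolecular Diels–Alder reaction of a 1,7,9-decatrienoate as known for trans-fused octalins with an angular methyl, and the quaternary C2 and C4 tether carbons favour the folded, reactive rotamer. Ring B is closed by the cycloaddition itself (bonds C5–C10 and C8–C9, new C6=C7), and ring A is closed at the same time because the C5–C10 bond locks the four-atom C1–C4 tether into a chair. C9 and C10 follow from the E geometry of the enoate (CO2Me cis to the angular methyl), C8 from the E geometry of C7=C8 together with the endo ester (8-Me cis to CO2Me), and C5 from the E geometry of C5=C6 with the ester endo, which puts H-5 trans to the 10-methyl. The absolute sense comes from C3, because the tether chair that carries the silyloxy group equatorial presents one diene face to the dienophile. Two selectivities are needed, endo (trans-fused) over exo (cis-fused) and equatorial over axial C3–O; they rest on the secondary-orbital endo preference of the E-enoate and on the 1,3-diaxial penalty of an axial silyloxy group against H-1 and H-5. Both preferences are moderate, so the risk of the route is concentrated here and diastereomers are to be removed at this stage.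

Step 12
Reactants: 18 Δ6 adduct
Product: 19 methyl (3S,5S,9R,10R)-3-(TBSO)-2,2-(ethylenedioxy)drim-7-en-11-oate
Conditions: RhCl3·3H2O (10 mol%), EtOH, 75 °C
Reagents that add atoms: none
Why: Rhodium-hydride-catalysed positional olefin isomerization (syn addition, then β-hydride elimination of H-8 on the open face) should move the cis-disubstituted C6=C7 bond to the trisubstituted C7=C8 position, driven by relief of the 8-Me/10-Me 1,3-diaxial strain; it erases C8 and should stop before C8=C9, which would need a tertiary alkyl-rhodium.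

Step 13
Reactants: 19 Δ7 ester
Product: 20 (3S,5S,9R,10R)-3-(TBSO)-2,2-(ethylenedioxy)drim-7-en-11-ol
Conditions: LiAlH4 (1.5 equiv), Et2O, 0 °C → rt; H2O/NaOH work-up
Reagents that add atoms: none
Why: Hydride reduction of the hindered ester gives the C11 alcohol without enolizing the allylic C9 centre and without affecting ketal or silyl ether.

Step 14
Reactants: 20 C11 alcohol
Product: 21 (3S,5S,9R,10R)-3-(TBSO)-2,2-(ethylenedioxy)-11-(phenylsulfanyl)drim-7-ene
Conditions: PhSSPh (2 equiv), n-Bu3P (2 equiv), pyridine, rt → 50 °C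
Reagents that add atoms: diphenyl disulfide (c1ccccc1SSc1ccccc1)
Why: Hata thioetherification converts the primary alcohol into the phenyl sulfide by SN2 displacement of the alkoxyphosphonium group, avoiding a separate halide or sulfonate and any cationic conditions near the C7=C8 olefin.

Step 15
Reactants: 21 sulfide
Product: 23 (3S,5S,9R,10R)-3-(TBSO)-2,2-(ethylenedioxy)-11-(phenylsulfonyl)drim-7-ene, via sulfoxide 22 (not isolated)
Conditions: (NH4)6Mo7O24·4H2O (0.1 equiv), 30% H2O2 (4 equiv), EtOH, 0 °C → rt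
Reagents that add atoms: hydrogen peroxide (OO)
Why: Molybdate-catalysed peroxide oxidation takes sulfur through the sulfoxide to the sulfone chemoselectively, whereas a peracid would epoxidize the trisubstituted olefin.

Step 16
Reactants: 24 prenyl acetate
Product: 25 (2E)-4-hydroxy-3-methylbut-2-en-1-yl acetate
Conditions: SeO2 (0.3 equiv), t-BuOOH (2 equiv), CH2Cl2, rt; over-oxidized enal removed by chromatography
Reagents that add atoms: selenium dioxide (O=[Se]=O); tert-butyl hydroperoxide (CC(C)(C)OO)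
Why: Riley allylic oxidation (ene reaction, then [2,3]-sigmatropic shift) hydroxylates the methyl group trans to the CH2OAc chain and so gives the E allylic alcohol.

Step 17
Reactants: 25 allylic alcohol
Product: 26 (2E)-4-bromo-3-methylbut-2-en-1-yl acetate
Conditions: CBr4 (1.2 equiv), PPh3 (1.25 equiv), CH2Cl2, 0 °C
Reagents that add atoms: carbon tetrabromide (BrC(Br)(Br)Br)
Why: Appel bromination converts the primary allylic alcohol into the bromide by SN2 without allylic transposition, loss of E geometry or harm to the acetate.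

Step 18
Reactants: 23 C11 sulfone; 26 allylic bromide
Product: 28 (3S,5S,9R,10R,13E)-3-(TBSO)-2,2-(ethylenedioxy)-11-(phenylsulfonyl)labda-7,13-dien-15-yl acetate (C11 epimers), via lithiated sulfone 27 (not isolated)
Conditions: n-BuLi (1.05 equiv), THF, −78 °C; then 26 (1.3 equiv), −78 → −40 °C
Reagents that add atoms: none
Why: Alkylation of the α-sulfonyl carbanion with the primary allylic bromide forms C11–C12 by SN2 at low temperature, faster than attack on the acetate, and the new C11 centre is irrelevant because sulfur is removed next.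

Step 19
Reactants: 28 alkylated sulfone
Product: 29 (3S,5S,9R,10S,13E)-3-(TBSO)-2,2-(ethylenedioxy)labda-7,13-dien-15-yl acetate
Conditions: Na(Hg) (5% Na, 6 equiv), Na2HPO4 (8 equiv), MeOH/THF, −20 °C
Reagents that add atoms: none
Why: Buffered sodium amalgam reductive desulfonylation cleaves the C–S bond by electron transfer to the arylsulfonyl group, and at −20 °C with phosphate buffer the acetate and the isolated olefins should survive.

Step 20
Reactants: 29 protected target
Product: 31 (3S,5S,9R,10S,13E)-3-hydroxy-2-oxolabda-7,13-dien-15-yl acetate (CNP0164008.1), via silyloxy ketone 30 (not isolated)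
Conditions: TsOH·H2O (0.2 equiv), MeCN/H2O (10:1), 40 °C; then 48% aq. HF, rt
Reagents that add atoms: water (O)
Why: Acid-catalysed ketal hydrolysis, helped by relief of the axial C–O/methyl interactions at C2, followed in the same flask by HF desilylation frees the α-ketol under mildly acidic, non-basic conditions, so C3 should not epimerize, the ketol should not transpose, and the allylic acetate and trisubstituted olefins should persist.

Compound list
1 | (S)-pantolactone, (3S)-3-hydroxy-4,4-dimethyloxolan-2-one | CC1(C)COC(=O)[C@H]1O | starting material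
2 | (2S)-2,4-dihydroxy-N-methoxy-N,3,3-trimethylbutanamide | CON(C)C(=O)[C@@H](O)C(C)(C)CO | intermediate
3 | (2S)-2,4-bis(tert-butyldimethylsilyloxy)-N-methoxy-N,3,3-trimethylbutanamide | CON(C)C(=O)[C@@H](O[Si](C)(C)C(C)(C)C)C(C)(C)CO[Si](C)(C)C(C)(C)C | intermediate
4 | 2-methylallylmagnesium chloride | CC(=C)C[Mg]Cl | starting material
5 | chloromagnesium alkoxide of the tetrahedral adduct of 3 and 4 (N-methoxy chelate, carbinol carbon unassigned) | CON(C)C(CC(C)=C)(O[Mg]Cl)[C@@H](O[Si](C)(C)C(C)(C)C)C(C)(C)CO[Si](C)(C)C(C)(C)C | intermediate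
6 | (5S)-5,7-bis(tert-butyldimethylsilyloxy)-2,6,6-trimethylhept-1-en-4-one | CC(=C)CC(=O)[C@@H](O[Si](C)(C)C(C)(C)C)C(C)(C)CO[Si](C)(C)C(C)(C)C | intermediate
7 | 2-[(1S)-1,3-bis(tert-butyldimethylsilyloxy)-2,2-dimethylpropyl]-2-(2-methylprop-2-en-1-yl)-1,3-dioxolane | CC(=C)CC1(OCCO1)[C@@H](O[Si](C)(C)C(C)(C)C)C(C)(C)CO[Si](C)(C)C(C)(C)C | intermediate
8 | secondary ozonide of 7 (3-methyl-1,2,4-trioxolane, ring carbon unassigned) | CC1(CC2(OCCO2)[C@@H](O[Si](C)(C)C(C)(C)C)C(C)(C)CO[Si](C)(C)C(C)(C)C)OCOO1 | intermediate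
9 | 1-{2-[(1S)-1,3-bis(tert-butyldimethylsilyloxy)-2,2-dimethylpropyl]-1,3-dioxolan-2-yl}propan-2-one | CC(=O)CC1(OCCO1)[C@@H](O[Si](C)(C)C(C)(C)C)C(C)(C)CO[Si](C)(C)C(C)(C)C | intermediate
10 | trimethyl phosphonoacetate | COC(=O)CP(=O)(OC)OC | starting material
11 | sodium salt of the trimethyl phosphonoacetate carbanion | [Na+].COC(=O)[CH-]P(=O)(OC)OC | intermediate
12 | methyl (2E)-4-{2-[(1S)-1,3-bis(tert-butyldimethylsilyloxy)-2,2-dimethylpropyl]-1,3-dioxolan-2-yl}-3-methylbut-2-enoate | COC(=O)/C=C(\C)CC1(OCCO1)[C@@H](O[Si](C)(C)C(C)(C)C)C(C)(C)CO[Si](C)(C)C(C)(C)C | intermediate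
13 | methyl (2E)-4-{2-[(1S)-1-(tert-butyldimethylsilyloxy)-3-hydroxy-2,2-dimethylpropyl]-1,3-dioxolan-2-yl}-3-methylbut-2-enoate | COC(=O)/C=C(\C)CC1(OCCO1)[C@@H](O[Si](C)(C)C(C)(C)C)C(C)(C)CO | intermediate
14 | methyl (2E)-4-{2-[(1S)-1-(tert-butyldimethylsilyloxy)-2,2-dimethyl-3-oxopropyl]-1,3-dioxolan-2-yl}-3-methylbut-2-enoate | COC(=O)/C=C(\C)CC1(OCCO1)[C@@H](O[Si](C)(C)C(C)(C)C)C(C)(C)C=O | intermediate
15 | methyl (2E)-4-{2-[(1S,3E)-1-(tert-butyldimethylsilyloxy)-4-iodo-2,2-dimethylbut-3-en-1-yl]-1,3-dioxolan-2-yl}-3-methylbut-2-enoate | COC(=O)/C=C(\C)CC1(OCCO1)[C@@H](O[Si](C)(C)C(C)(C)C)C(C)(C)/C=C/I | intermediate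
16 | (E)-prop-1-enylboronic acid | C/C=C/B(O)O | starting material
17 | methyl (2E,6S,8E,10E)-6-(tert-butyldimethylsilyloxy)-5,5-(ethylenedioxy)-3,7,7-trimethyldodeca-2,8,10-trienoate | COC(=O)/C=C(\C)CC1(OCCO1)[C@@H](O[Si](C)(C)C(C)(C)C)C(C)(C)/C=C/C=C/C | intermediate
18 | methyl (3S,5S,8R,9R,10R)-3-(tert-butyldimethylsilyloxy)-2,2-(ethylenedioxy)drim-6-en-11-oate; trans-fused, 8-Me, 9-CO2Me, 10-Me and 3-OTBS cis, H-5 trans to 10-Me | COC(=O)[C@@H]1[C@H](C)C=C[C@@H]2C(C)(C)[C@H](O[Si](C)(C)C(C)(C)C)C3(OCCO3)C[C@@]12C | intermediate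
19 | methyl (3S,5S,9R,10R)-3-(tert-butyldimethylsilyloxy)-2,2-(ethylenedioxy)drim-7-en-11-oate | COC(=O)[C@@H]1C(C)=CC[C@@H]2C(C)(C)[C@H](O[Si](C)(C)C(C)(C)C)C3(OCCO3)C[C@@]12C | intermediate
20 | (3S,5S,9R,10R)-3-(tert-butyldimethylsilyloxy)-2,2-(ethylenedioxy)drim-7-en-11-ol | OC[C@@H]1C(C)=CC[C@@H]2C(C)(C)[C@H](O[Si](C)(C)C(C)(C)C)C3(OCCO3)C[C@@]12C | intermediate
21 | (3S,5S,9R,10R)-3-(tert-butyldimethylsilyloxy)-2,2-(ethylenedioxy)-11-(phenylsulfanyl)drim-7-ene | c1ccccc1SC[C@@H]1C(C)=CC[C@@H]2C(C)(C)[C@H](O[Si](C)(C)C(C)(C)C)C3(OCCO3)C[C@@]12C | intermediate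
22 | (3S,5S,9R,10R)-3-(tert-butyldimethylsilyloxy)-2,2-(ethylenedioxy)-11-(phenylsulfinyl)drim-7-ene (sulfur epimers) | O=S(c1ccccc1)C[C@@H]1C(C)=CC[C@@H]2C(C)(C)[C@H](O[Si](C)(C)C(C)(C)C)C3(OCCO3)C[C@@]12C | intermediate
23 | (3S,5S,9R,10R)-3-(tert-butyldimethylsilyloxy)-2,2-(ethylenedioxy)-11-(phenylsulfonyl)drim-7-ene | O=S(=O)(c1ccccc1)C[C@@H]1C(C)=CC[C@@H]2C(C)(C)[C@H](O[Si](C)(C)C(C)(C)C)C3(OCCO3)C[C@@]12C | intermediate
24 | prenyl acetate, 3-methylbut-2-en-1-yl acetate | CC(=O)OCC=C(C)C | starting material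
25 | (2E)-4-hydroxy-3-methylbut-2-en-1-yl acetate | CC(=O)OC/C=C(\C)CO | intermediate
26 | (2E)-4-bromo-3-methylbut-2-en-1-yl acetate | CC(=O)OC/C=C(\C)CBr | intermediate
27 | 11-lithio derivative of sulfone 23 | [Li]C([C@@H]1C(C)=CC[C@@H]2C(C)(C)[C@H](O[Si](C)(C)C(C)(C)C)C3(OCCO3)C[C@@]12C)S(=O)(=O)c1ccccc1 | intermediate
28 | (3S,5S,9R,10R,13E)-3-(tert-butyldimethylsilyloxy)-2,2-(ethylenedioxy)-11-(phenylsulfonyl)labda-7,13-dien-15-yl acetate (C11 epimers) | CC(=O)OC/C=C(\C)CC([C@@H]1C(C)=CC[C@@H]2C(C)(C)[C@H](O[Si](C)(C)C(C)(C)C)C3(OCCO3)C[C@@]12C)S(=O)(=O)c1ccccc1 | intermediate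
29 | (3S,5S,9R,10S,13E)-3-(tert-butyldimethylsilyloxy)-2,2-(ethylenedioxy)labda-7,13-dien-15-yl acetate (the C10 descriptor changes only because CIP priorities change once sulfur has left C11) | CC(=O)OC/C=C(\C)CC[C@@H]1C(C)=CC[C@@H]2C(C)(C)[C@H](O[Si](C)(C)C(C)(C)C)C3(OCCO3)C[C@@]12C | intermediate
30 | (3S,5S,9R,10S,13E)-3-(tert-butyldimethylsilyloxy)-2-oxolabda-7,13-dien-15-yl acetate | CC(=O)OC/C=C(\C)CC[C@@H]1C(C)=CC[C@@H]2C(C)(C)[C@H](O[Si](C)(C)C(C)(C)C)C(=O)C[C@@]12C | intermediate
31 | (3S,5S,9R,10S,13E)-3-hydroxy-2-oxolabda-7,13-dien-15-yl acetate, CNP0164008.1 | CC(=O)OC/C=C(\C)CC[C@@H]1C(C)=CC[C@@H]2C(C)(C)[C@H](O)C(=O)C[C@@]12C | target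

Total step count: 20. Longest linear sequence: 18 steps (steps 1–15, then 18–20); steps 16–17 form the side branch.

Steps most likely to fail

Step 11 (key cycloaddition). The β,β-disubstituted enoate needs about 190 °C. At that temperature the endo/exo and chair-face preferences shrink, the cycloaddition may be slow, and the enoate geometry may drift, so cis-fused or C3-mismatched adducts may form. The fallback changes the activating group of the dienophile so that the ring closure runs far cooler. It sets out from 17: i-Bu2AlH (CH2Cl2, −78 °C) should give (2E,6S,8E,10E)-6-(TBSO)-5,5-(ethylenedioxy)-3,7,7-trimethyldodeca-2,8,10-trien-1-ol F1, and MnO2 should give the corresponding trienal F2. The much more reactive enal should cyclize near 80–110 °C in toluene through the same endo/chair topology to the Δ6 adduct aldehyde F3. NaBH4 then gives the Δ6 C11 alcohol F4, and the RhCl3·3H2O isomerization of step 12 applied to F4 comes back to the route at 20.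

Step 12 (olefin transposition). The rhodium hydride may fail to engage the hindered cis olefin, may walk on toward C5 or C9, or the HCl formed in hot ethanol may loosen the ketal or the silyl ether. The fallback is a stepwise, stoichiometric transposition through a C7 ketone, setting out from 18. Hydroboration (BH3·SMe2, THF, 0 °C) on the face opposite the three cis substituents, then NaBO3·4H2O, should give the 7-hydroxy ester F5 (boron at C7 because C6 is flanked by the neopentyl C5). Dess–Martin oxidation gives the 7-ketone F6. Tf2O with 2,6-di-tert-butyl-4-methylpyridine gives the more substituted C7=C8 enol triflate F7. Palladium-catalysed formate reduction (Pd(OAc)2, PPh3, n-Bu3N, HCO2H, DMF, 60 °C) replaces OTf by hydrogen and comes back to the route at 19.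

Step 4 (ketalization). Ketal formation at the hindered α-silyloxy ketone may be sluggish, and during long exposure to TMSOTf the olefin may migrate into conjugation or the C5 silyl ether may take part and give a cyclic mixed ketal. The fallback builds the dioxolane by conjugate addition instead of carbonyl ketalization, setting out from 3. i-Bu2AlH (THF, −78 °C) gives (2S)-2,4-bis(TBSO)-3,3-dimethylbutanal F8. Ohira–Bestmann homologation (dimethyl (1-diazo-2-oxopropyl)phosphonate, K2CO3, MeOH) gives (3R)-3,5-bis(TBSO)-4,4-dimethylpent-1-yne F9. Lithiation (n-BuLi) and acylation with N-methoxy-N-methylacetamide give (5R)-5,7-bis(TBSO)-6,6-dimethylhept-3-yn-2-one F10. Base-catalysed double oxa-Michael addition of ethylene glycol (NaH cat., THF) places both oxygens on the β-carbon C2 and comes back to the route at 9, by-passing 6, 7 and the ozonolysis.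

Further compounds
F1 | step 11 | (2E,6S,8E,10E)-6-(tert-butyldimethylsilyloxy)-5,5-(ethylenedioxy)-3,7,7-trimethyldodeca-2,8,10-trien-1-ol | OC/C=C(\C)CC1(OCCO1)[C@@H](O[Si](C)(C)C(C)(C)C)C(C)(C)/C=C/C=C/C
F2 | step 11 | (2E,6S,8E,10E)-6-(tert-butyldimethylsilyloxy)-5,5-(ethylenedioxy)-3,7,7-trimethyldodeca-2,8,10-trienal | O=C/C=C(\C)CC1(OCCO1)[C@@H](O[Si](C)(C)C(C)(C)C)C(C)(C)/C=C/C=C/C
F3 | step 11 | (3S,5S,8R,9R,10R)-3-(tert-butyldimethylsilyloxy)-2,2-(ethylenedioxy)drim-6-en-11-al | O=C[C@@H]1[C@H](C)C=C[C@@H]2C(C)(C)[C@H](O[Si](C)(C)C(C)(C)C)C3(OCCO3)C[C@@]12C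
F4 | step 11 | (3S,5S,8R,9R,10R)-3-(tert-butyldimethylsilyloxy)-2,2-(ethylenedioxy)drim-6-en-11-ol | OC[C@@H]1[C@H](C)C=C[C@@H]2C(C)(C)[C@H](O[Si](C)(C)C(C)(C)C)C3(OCCO3)C[C@@]12C
F5 | step 12 | methyl 3-(tert-butyldimethylsilyloxy)-2,2-(ethylenedioxy)-7-hydroxydriman-11-oate, 7-OH cis to H-5, other centres as in 18 | COC(=O)[C@@H]1[C@H](C)[C@@H](O)C[C@@H]2C(C)(C)[C@H](O[Si](C)(C)C(C)(C)C)C3(OCCO3)C[C@@]12C
F6 | step 12 | methyl 3-(tert-butyldimethylsilyloxy)-2,2-(ethylenedioxy)-7-oxodriman-11-oate, centres as in 18 | COC(=O)[C@@H]1[C@H](C)C(=O)C[C@@H]2C(C)(C)[C@H](O[Si](C)(C)C(C)(C)C)C3(OCCO3)C[C@@]12C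
F7 | step 12 | methyl (3S,5S,9S,10R)-3-(tert-butyldimethylsilyloxy)-2,2-(ethylenedioxy)-7-(trifluoromethylsulfonyloxy)drim-7-en-11-oate | COC(=O)[C@@H]1C(C)=C(OS(=O)(=O)C(F)(F)F)C[C@@H]2C(C)(C)[C@H](O[Si](C)(C)C(C)(C)C)C3(OCCO3)C[C@@]12C
F8 | step 4 | (2S)-2,4-bis(tert-butyldimethylsilyloxy)-3,3-dimethylbutanal | O=C[C@@H](O[Si](C)(C)C(C)(C)C)C(C)(C)CO[Si](C)(C)C(C)(C)C
F9 | step 4 | (3R)-3,5-bis(tert-butyldimethylsilyloxy)-4,4-dimethylpent-1-yne | C#C[C@@H](O[Si](C)(C)C(C)(C)C)C(C)(C)CO[Si](C)(C)C(C)(C)C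
F10 | step 4 | (5R)-5,7-bis(tert-butyldimethylsilyloxy)-6,6-dimethylhept-3-yn-2-one | CC(=O)C#C[C@@H](O[Si](C)(C)C(C)(C)C)C(C)(C)CO[Si](C)(C)C(C)(C)C
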